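**Retrosynthetic overview** (ring A = benzene ring, ring B = hemiketal pyranone, ring C = 4-hydroxy-2-pyranone)
1. The (2R)-hemiketal comes from the racemic hemiketal; C2 is labile and is fixed last by chiral-phase resolution with racemisation and recycle of the unwanted enantiomer.
2. Rings A and B are disconnected together: a Diels–Alder benzannulation of an alkynyl 1,3-diketone with 1-methoxy-1,3-bis(trimethylsilyloxy)buta-1,3-diene gives the resorcinol ring, and the freed ortho-phenol then closes onto the β-ketone.
3. The alkynyl 1,3-diketone comes from terminal acylation of the trianion of 6-acetonyl-4-hydroxy-2-pyranone with an alkynyl Weinreb amide made from 5-methylhex-1-yne.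
4. The acetonylpyranone comes from the dianion of triacetic acid lactone and N-methoxy-N-methylacetamide.
5. Ring order: C is bought, then A (cycloaddition and aromatisation) and B (hemiketal) are formed in the same flask.

Assumption: the hemiketal carbon C2 (R, as derived from the given SMILES) can racemise through the ring-opened 1,3-diketone, so it is fixed in the last step and the product is handled cold, near neutral and without alcohols.

**Route**

Step 1
Reactants: 1 5-methylhex-1-yne; 2 N-methoxy-N-methylcarbamoyl chloride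
Product: 3 N-methoxy-N,6-dimethylhept-2-ynamide
Conditions: n-BuLi, THF, −78 °C; then 2, −78 to 0 °C
Reagents that add atoms: none
Why: The lithium acetylide of 1 displaces chloride at the carbamoyl carbon (nucleophilic acyl substitution) and the resulting Weinreb amide does not react further at low temperature; no stereocentre is formed.

Step 2
Reactants: 4 4-hydroxy-6-methyl-2H-pyran-2-one; 5 N-methoxy-N-methylacetamide
Product: 6 4-hydroxy-6-(2-oxopropyl)-2H-pyran-2-one
Conditions: LiN(iPr)2 (2.2 equiv), THF/DMPU, −78 to −30 °C; then 5, −78 to −20 °C; cold 1 M HCl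
Reagents that add atoms: none
Why: The O,C-dianion of 4 reacts at its C6-methyl carbanion, and the chelated tetrahedral adduct of the Weinreb amide survives until the acidic quench, so only one acetyl group is introduced (Harris-type pyranone dianion acylation, Weinreb ketone synthesis); no stereocentre is formed.

Step 3
Reactants: 6 4-hydroxy-6-(2-oxopropyl)-2H-pyran-2-one; 3 N-methoxy-N,6-dimethylhept-2-ynamide
Product: 7 4-hydroxy-6-(9-methyl-2,4-dioxodec-5-yn-1-yl)-2H-pyran-2-one
Conditions: LiN(iPr)2 (3.1 equiv), THF/DMPU, −78 to −20 °C; then 3 (0.9 equiv), −78 °C; inverse quench into cold 1 M HCl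
Reagents that add atoms: none
Why: In the trianion of 6 the last-formed terminal CH2 carbanion is the most nucleophilic site and adds 1,2 to the Weinreb ynamide, whose chelated tetrahedral adduct keeps the ynone masked from conjugate addition until the cold acidic quench, which also protonates the released N,O-dimethylhydroxylamine (Harris polyanion acylation); no stereocentre is formed.

Step 4
Reactants: 8 methyl acetoacetate
Product: 10 1-methoxy-1,3-bis(trimethylsilyloxy)buta-1,3-diene, via methyl 3-(trimethylsilyloxy)but-2-enoate 9 (not isolated)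
Conditions: Me3SiCl, Et3N, hexane, 23 °C; filter, concentrate; then LiN(iPr)2, THF, −78 °C; Me3SiCl, −78 to 0 °C; distil
Reagents that add atoms: chlorotrimethylsilane, C[Si](C)(C)Cl
Why: O-silylation of the enol of 8, then kinetic γ-deprotonation of the vinylogous ester 9 and O-silylation of the dienolate, gives the 1,1,3-trioxygenated diene (standard preparation of Chan's diene); no stereocentre is formed.

Step 5
Reactants: 7 4-hydroxy-6-(9-methyl-2,4-dioxodec-5-yn-1-yl)-2H-pyran-2-one; 10 1-methoxy-1,3-bis(trimethylsilyloxy)buta-1,3-diene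
Product: 15 (2RS)-2,7-dihydroxy-2-[(4-hydroxy-2-oxo-2H-pyran-6-yl)methyl]-5-(3-methylbutyl)-2,3-dihydro-4H-chromen-4-one (racemic hemiketal), via bis-silyl ynedione 11 (not isolated), via Diels–Alder cycloadduct 12 (not isolated), via silylated arene 13 (not isolated), via open-chain aryl diketone 14 (not isolated)
Conditions: N,O-bis(trimethylsilyl)acetamide (2.1 equiv), toluene, 23 °C; then 10 (3 equiv, two portions), 105 °C, sealed tube, 16 h; then THF/0.5 M aq citric acid, 0 °C
Reagents that add atoms: N,O-bis(trimethylsilyl)acetamide, CC(=N[Si](C)(C)C)O[Si](C)(C)C (its silyl groups are carried only by 11, 12 and 13 and are gone in 15)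
Why: Silylation masks the two acidic OH groups and blocks closure of the diketone enol onto the alkyne, the electron-rich diene then adds to the ynone in a thermal Diels–Alder reaction with its nucleophilic CH2 terminus on the alkyne carbon bearing the 3-methylbutyl group, loss of methanol aromatises the adduct to ring A with oxygen ortho and para to the acyl group (Chan–Brassard-type benzannulation), and mild hydrolysis frees the ortho phenol, which adds to the β-ketone to close hemiketal ring B in the same operation, C2 being formed as a racemate because this closure is reversible and unbiased.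

Step 6
Reactants: 15 (2RS)-2,7-dihydroxy-2-[(4-hydroxy-2-oxo-2H-pyran-6-yl)methyl]-5-(3-methylbutyl)-2,3-dihydro-4H-chromen-4-one
Product: 16 (2R)-2,7-dihydroxy-2-[(4-hydroxy-2-oxo-2H-pyran-6-yl)methyl]-5-(3-methylbutyl)-2,3-dihydro-4H-chromen-4-one
Conditions: preparative chiral SFC, immobilised amylose tris(3,5-dimethylphenylcarbamate) phase, CO2/MeCN (0.1% AcOH), 10 °C; fractions evaporated below 10 °C; (2S) fraction: Et3N (5 mol%), MeCN, 23 °C, then AcOH, re-injected
Reagents that add atoms: none
Why: C2 is the only stereocentre and is set here by resolution on a chiral stationary phase under cold, weakly acidic, alcohol-free conditions where ring–chain tautomerism is slow, the (2R) fraction (assigned by measured against calculated ECD) being kept and the (2S) fraction racemised through the open diketone and recycled (chromatographic enantiomer resolution with racemisation–recycle).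

**Compound list**
1 | 5-methylhex-1-yne | CC(C)CCC#C | starting material
2 | N-methoxy-N-methylcarbamoyl chloride | CON(C)C(=O)Cl | starting material
3 | N-methoxy-N,6-dimethylhept-2-ynamide | CC(C)CCC#CC(=O)N(C)OC | intermediate
4 | 4-hydroxy-6-methyl-2H-pyran-2-one (triacetic acid lactone) | Cc1cc(O)cc(=O)o1 | starting material
5 | N-methoxy-N-methylacetamide | CC(=O)N(C)OC | starting material
6 | 4-hydroxy-6-(2-oxopropyl)-2H-pyran-2-one | CC(=O)Cc1cc(O)cc(=O)o1 | intermediate
7 | 4-hydroxy-6-(9-methyl-2,4-dioxodec-5-yn-1-yl)-2H-pyran-2-one (exists as the diketone enol) | CC(C)CCC#CC(=O)CC(=O)Cc1cc(O)cc(=O)o1 | intermediate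
8 | methyl acetoacetate (methyl 3-oxobutanoate) | COC(=O)CC(C)=O | starting material
9 | methyl 3-(trimethylsilyloxy)but-2-enoate (E/Z mixture) | COC(=O)C=C(C)O[Si](C)(C)C | intermediate (not isolated)
10 | 1-methoxy-1,3-bis(trimethylsilyloxy)buta-1,3-diene (C1=C2 geometry not controlled; it is lost on aromatisation) | COC(O[Si](C)(C)C)=CC(=C)O[Si](C)(C)C | intermediate
11 | 6-[(2Z)-9-methyl-4-oxo-2-(trimethylsilyloxy)dec-2-en-5-yn-1-yl]-4-(trimethylsilyloxy)-2H-pyran-2-one (the silyl group shuttles between the two diketone oxygens; the reacting ynone form is drawn) | CC(C)CCC#CC(=O)/C=C(\O[Si](C)(C)C)Cc1cc(O[Si](C)(C)C)cc(=O)o1 | intermediate (not isolated)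
12 | (2Z)-1-[6-methoxy-2-(3-methylbutyl)-4,6-bis(trimethylsilyloxy)cyclohexa-1,4-dien-1-yl]-3-(trimethylsilyloxy)-4-[2-oxo-4-(trimethylsilyloxy)-2H-pyran-6-yl]but-2-en-1-one (racemic at the ketal carbon) | COC1(O[Si](C)(C)C)C=C(O[Si](C)(C)C)CC(CCC(C)C)=C1C(=O)/C=C(\O[Si](C)(C)C)Cc1cc(O[Si](C)(C)C)cc(=O)o1 | intermediate (not isolated)
13 | (2Z)-1-[2-(3-methylbutyl)-4,6-bis(trimethylsilyloxy)phenyl]-3-(trimethylsilyloxy)-4-[2-oxo-4-(trimethylsilyloxy)-2H-pyran-6-yl]but-2-en-1-one | CC(C)CCc1cc(O[Si](C)(C)C)cc(O[Si](C)(C)C)c1C(=O)/C=C(\O[Si](C)(C)C)Cc1cc(O[Si](C)(C)C)cc(=O)o1 | intermediate (not isolated)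
14 | 1-[2,4-dihydroxy-6-(3-methylbutyl)phenyl]-4-(4-hydroxy-2-oxo-2H-pyran-6-yl)butane-1,3-dione | CC(C)CCc1cc(O)cc(O)c1C(=O)CC(=O)Cc1cc(O)cc(=O)o1 | intermediate (not isolated)
15 | (2RS)-2,7-dihydroxy-2-[(4-hydroxy-2-oxo-2H-pyran-6-yl)methyl]-5-(3-methylbutyl)-2,3-dihydro-4H-chromen-4-one (racemate) | CC(C)CCc1cc(O)cc2c1C(=O)CC(O)(Cc1cc(O)cc(=O)o1)O2 | intermediate
16 | (2R)-2,7-dihydroxy-2-[(4-hydroxy-2-oxo-2H-pyran-6-yl)methyl]-5-(3-methylbutyl)-2,3-dihydro-4H-chromen-4-one | CC(C)CCc1cc(O)cc2c1C(=O)C[C@@](O)(Cc1cc(O)cc(=O)o1)O2 | target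

**Step count and risk**
Total steps: 6. Longest linear sequence: 4 steps (4 → 6 → 7 → 15 → 16; steps 2, 3, 5, 6).

Most likely to fail, in this order:

Step 5. The ynone in 11 is flanked by a silyloxy-enone and is only a moderately activated dienophile, the diene is thermally fragile, and loss of Me3SiOH instead of methanol would give an aryl methyl ether that cannot close ring B. The fallback builds ring A on a simple alkynoate and closes ring B by a Claisen aroylation. It sets out from 1 and 10. n-BuLi then methyl chloroformate convert 1 into methyl 6-methylhept-2-ynoate F1. F1 and 10 (neat, 130 °C, then dilute HCl/THF) give methyl 2,4-dihydroxy-6-(3-methylbutyl)benzoate F2. TBSOTf and 2,6-lutidine give methyl 2,4-bis(tert-butyldimethylsilyloxy)-6-(3-methylbutyl)benzoate F3. The trianion of 6 (LiN(iPr)2, 4.2 equiv) is aroylated by F3 to give 1-[2,4-bis(tert-butyldimethylsilyloxy)-6-(3-methylbutyl)phenyl]-4-(4-hydroxy-2-oxo-2H-pyran-6-yl)butane-1,3-dione F4. Bu4NF/AcOH in THF at 0 °C frees the phenols, the open-chain diketone 14 closes, and the fallback comes back to the route at 15.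

Step 3. Risks are conjugate addition to the ynamide, proton transfer, poor solubility of the trianion, and cyclisation of 7 to a 4-pyranone on work-up. The fallback makes the same bond by aldol addition and oxidation. It sets out from 1 and 6. n-BuLi then DMF convert 1 into 6-methylhept-2-ynal F5. The trianion of 6 adds to F5 at −78 °C to give racemic 4-hydroxy-6-(4-hydroxy-9-methyl-2-oxodec-5-yn-1-yl)-2H-pyran-2-one F6. MnO2 in CH2Cl2 oxidises the propargylic alcohol and the fallback comes back to the route at 7.

Step 6. Risks are racemisation on the column or during evaporation, and insufficient resolution. The fallback fixes C2 by crystallisation-induced diastereomer transformation. It sets out from 15. One equivalent of quinidine or quinine (the one that delivers the 2R salt as the solid) in MeCN/i-PrOAc is slurry-aged at 20 °C; the tertiary amine lets the hemiketal epimerise in solution through the open diketone while the less soluble salt, quinidinium or quininium (2R)-6-{[2,7-dihydroxy-5-(3-methylbutyl)-4-oxo-3,4-dihydro-2H-chromen-2-yl]methyl}-2-oxo-2H-pyran-4-olate F7, crystallises. The filtered salt is partitioned between EtOAc and cold 0.5 M aq KHSO4 and the fallback comes back to the route at 16. Which diastereomeric salt crystallises must be established once by X-ray.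

**Further compounds**
F1 | step 5 | methyl 6-methylhept-2-ynoate | CC(C)CCC#CC(=O)OC
F2 | step 5 | methyl 2,4-dihydroxy-6-(3-methylbutyl)benzoate | COC(=O)c1c(O)cc(O)cc1CCC(C)C
F3 | step 5 | methyl 2,4-bis(tert-butyldimethylsilyloxy)-6-(3-methylbutyl)benzoate | COC(=O)c1c(O[Si](C)(C)C(C)(C)C)cc(O[Si](C)(C)C(C)(C)C)cc1CCC(C)C
F4 | step 5 | 1-[2,4-bis(tert-butyldimethylsilyloxy)-6-(3-methylbutyl)phenyl]-4-(4-hydroxy-2-oxo-2H-pyran-6-yl)butane-1,3-dione | CC(C)CCc1cc(O[Si](C)(C)C(C)(C)C)cc(O[Si](C)(C)C(C)(C)C)c1C(=O)CC(=O)Cc1cc(O)cc(=O)o1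
F5 | step 3 | 6-methylhept-2-ynal | CC(C)CCC#CC=O
F6 | step 3 | 4-hydroxy-6-(4-hydroxy-9-methyl-2-oxodec-5-yn-1-yl)-2H-pyran-2-one (racemic) | CC(C)CCC#CC(O)CC(=O)Cc1cc(O)cc(=O)o1
F7 | step 6 | quinidinium or quininium (2R)-6-{[2,7-dihydroxy-5-(3-methylbutyl)-4-oxo-3,4-dihydro-2H-chromen-2-yl]methyl}-2-oxo-2H-pyran-4-olate (alkaloid stereochemistry not shown) | CC(C)CCc1cc(O)cc2c1C(=O)C[C@@](O)(Cc1cc([O-])cc(=O)o1)O2.COC1=CC2=C(C=CN=C2C=C1)C(C3CC4CC[NH+]3CC4C=C)O
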